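A direct plan would keep a bought chromanone as rings A and C and attach ring B to its C3.
It would silylate 7-hydroxychroman-4-one A1 to the bis-silyl enol ether A2, arylate C3 of A2 with veratrole A3 after umpolung by a trivalent-iodine oxidant to reach the isoflavanone A4, dehydrogenate A4 to the 7-hydroxyisoflavone A5 and O-prenylate A5 last.
Weak point 1, the C3 arylation of A2 by the simple arene A3: this reaction type is unproven for unactivated arenes, would need a large excess of A3 at low temperature, and would compete with α-oxygenation and with attack at the other free positions of A3.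
Weak point 2, the dehydrogenation of A4 to A5: a pure redox correction that builds nothing and erases a stereocentre that first had to be made, with a quinone oxidant acting on a free phenol beside an electron-rich aryl ring.
Weak point 3, the silylation of A1 to A2, the later desilylation and the late prenylation of A5: the phenol would have to be masked and unmasked, and the prenyl group could only come at the very end because the oxidants of the sequence would attack its alkene.

**Retrosynthetic overview**
Ring C is cut at O1–C8a to an enolate and an aryl fluoride; the C4 carbonyl sits ortho to C8a and activates it for SNAr. The C3–C4 bond is traced back to a 1,2-aroyl shift, so the branched isoflavone skeleton (C3 bearing ring B and C4, C2 an unsubstituted CH on O1) comes from the linear skeleton of chalcone epoxide 6, with C2 the former α-carbon and O1 the epoxide oxygen.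
Epoxide 6 comes from chalcone 5, made by Claisen–Schmidt condensation of ketone 3 with veratraldehyde 4; rings A and B are bought and ring C closes last, in the key step.
The prenyl ether goes on first, because no step uses an electrophilic oxidant, a strong Brønsted acid or zerovalent palladium. Fluorine marks the site of O1, so no protecting group is needed, nothing is dehydrogenated afterwards, and the only stereocentres (the racemic trans-epoxide) are consumed in the next step.

Key step: step 4

Remark: 2'-fluoro-4'-hydroxyacetophenone 1 is taken as a commercial compound. Target 8 is achiral; the SMILES of epoxide 6 shows one enantiomer of the racemic trans pair.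

Step 1
Reactants: 1 1-(2-fluoro-4-hydroxyphenyl)ethan-1-one; 2 prenyl bromide (1-bromo-3-methylbut-2-ene)
Product: 3 1-[2-fluoro-4-(3-methylbut-2-en-1-yloxy)phenyl]ethan-1-one
Conditions: K2CO3 (1.5 equiv), 2 (1.2 equiv), acetone, reflux
Reagents that add atoms: none
Why: Williamson ether synthesis, in which the phenoxide (the only acidic site) is O-alkylated by SN2 at the primary allylic bromide while the aryl fluoride is inert to carbonate in acetone; no stereocentre is formed.

Step 2
Reactants: 3 1-[2-fluoro-4-(3-methylbut-2-en-1-yloxy)phenyl]ethan-1-one; 4 veratraldehyde (3,4-dimethoxybenzaldehyde)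
Product: 5 (E)-3-(3,4-dimethoxyphenyl)-1-[2-fluoro-4-(3-methylbut-2-en-1-yloxy)phenyl]prop-2-en-1-one
Conditions: KOH (aq, 1.5 equiv), EtOH, 0 °C to rt; product collected by filtration
Reagents that add atoms: none
Why: Claisen–Schmidt (crossed aldol) condensation, in which the methyl ketone enolate adds to the non-enolisable aldehyde and E1cB loss of water gives the thermodynamic (E)-enone, which should crystallise before hydroxide can displace the fluoride; no stereocentre is formed.

Step 3
Reactants: 5 (E)-3-(3,4-dimethoxyphenyl)-1-[2-fluoro-4-(3-methylbut-2-en-1-yloxy)phenyl]prop-2-en-1-one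
Product: 6 racemic trans-epoxide [(2R*,3S*)-3-(3,4-dimethoxyphenyl)oxiran-2-yl][2-fluoro-4-(3-methylbut-2-en-1-yloxy)phenyl]methanone
Conditions: H2O2 (30 % aq, 3 equiv), NaOH (2 M aq, 0.5 equiv), MeOH/THF, 0 °C to rt; isolated by filtration or extraction, no silica gel
Reagents that add atoms: hydrogen peroxide, OO
Why: Weitz–Scheffer nucleophilic epoxidation, in which hydroperoxide adds in conjugate fashion to the enone only (the isolated electron-rich prenyl alkene is not an acceptor) and the enolate closes on the O–O bond after bond rotation, which sets the two new stereocentres trans to each other and racemic; both are consumed in step 4.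

Step 4
Reactants: 6 racemic trans-epoxide [(2R*,3S*)-3-(3,4-dimethoxyphenyl)oxiran-2-yl][2-fluoro-4-(3-methylbut-2-en-1-yloxy)phenyl]methanone
Product: 8 7-prenyloxy-3',4'-dimethoxyisoflavone, via α-formyl deoxybenzoin 7 (not isolated)
Conditions: BF3·OEt2 (0.3 equiv), CH2Cl2, −20 to 0 °C; then K2CO3 (3 equiv), DMF, CH2Cl2 distilled off, 80 °C
Reagents that add atoms: none
Why: BF3 opens the epoxide at the benzylic C–O bond to a cation stabilised by the para-methoxy group of ring B, and the aroyl group shifts from Cα to Cβ (House–Meinwald rearrangement of a chalcone oxide, the classical epoxide entry to isoflavones), which forms the C3–C4 bond and turns the linear chalcone skeleton into the branched one of 7 with the former Cα as an aldehyde. After the change to K2CO3/DMF the enolate oxygen of that aldehyde (the former epoxide oxygen, the future O1) attacks C8a, the fluorine-bearing carbon ortho to the C4 ketone, by addition–elimination (SNAr) through a ketone-stabilised Meisenheimer anion; the closest known reaction type is the closure of o-fluorobenzoyl β-dicarbonyl enolates to chromones and 4-quinolones. Ring C closes in a 6-endo-trig sense if C8a=C4a–C4=O is read as a β-fluoro enone, and only O-attack can give a six-membered ring, since C-attack would give a four-membered one. No stereocentre is formed, as the two epoxide centres and the labile centre of 7 end as the sp2 carbons C2 and C3. The step needs acyl over hydride migration, which the high migratory aptitude of an acyl group towards a strongly stabilised benzylic cation should secure. It also needs the prenyl ether to survive, which the low basicity of its oxygen (para to the ketone, a vinylogous ester), the substoichiometric Lewis acid at low temperature and an SNAr temperature far below that of an aryl prenyl ether Claisen rearrangement should secure.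

**Compound list**
1 | 1-(2-fluoro-4-hydroxyphenyl)ethan-1-one (2'-fluoro-4'-hydroxyacetophenone) | CC(=O)c1ccc(O)cc1F | starting material
2 | prenyl bromide (1-bromo-3-methylbut-2-ene) | CC(C)=CCBr | starting material
3 | 1-[2-fluoro-4-(3-methylbut-2-en-1-yloxy)phenyl]ethan-1-one | CC(=O)c1ccc(OCC=C(C)C)cc1F | intermediate
4 | veratraldehyde (3,4-dimethoxybenzaldehyde) | COc1ccc(C=O)cc1OC | starting material
5 | (E)-3-(3,4-dimethoxyphenyl)-1-[2-fluoro-4-(3-methylbut-2-en-1-yloxy)phenyl]prop-2-en-1-one | COc1ccc(/C=C/C(=O)c2ccc(OCC=C(C)C)cc2F)cc1OC | intermediate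
6 | racemic trans-[(2R*,3S*)-3-(3,4-dimethoxyphenyl)oxiran-2-yl][2-fluoro-4-(3-methylbut-2-en-1-yloxy)phenyl]methanone (one enantiomer drawn) | O=C(c1ccc(OCC=C(C)C)cc1F)[C@@H]1O[C@H]1c1ccc(OC)c(OC)c1 | intermediate
7 | 2-(3,4-dimethoxyphenyl)-3-[2-fluoro-4-(3-methylbut-2-en-1-yloxy)phenyl]-3-oxopropanal (α-formyl deoxybenzoin, mainly enolised, not isolated) | O=CC(c1ccc(OC)c(OC)c1)C(=O)c1ccc(OCC=C(C)C)cc1F | intermediate
8 | 7-prenyloxy-3',4'-dimethoxyisoflavone, 3-(3,4-dimethoxyphenyl)-7-(3-methylbut-2-en-1-yloxy)-4H-chromen-4-one (achiral) | COc1ccc(-c2coc3cc(OCC=C(C)C)ccc3c2=O)cc1OC | target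

Total step count: 4. Longest linear sequence: 4 steps.

**Steps most likely to fail**

Step 4 (key step). The Lewis acid may ionise the aryl prenyl ether, or hydride may migrate in place of the acyl group. The formyl group of 7 may also be lost by retro-Claisen cleavage before the SNAr closure. The fallback is a deoxybenzoin route that needs no Lewis acid and sets out from ketone 3. α-Arylation of 3 with 4-bromoveratrole F1 (Pd2(dba)3 as a zerovalent palladium source, Xantphos, K3PO4, toluene, 80 °C) should give the deoxybenzoin 2-(3,4-dimethoxyphenyl)-1-[2-fluoro-4-(3-methylbut-2-en-1-yloxy)phenyl]ethan-1-one F2. Oxidative addition of the aryl bromide is expected to outrun ionisation of the trisubstituted allyl ether. Condensation of F2 with N,N-dimethylformamide dimethyl acetal (toluene, 90 °C) should give the enaminone (E)-2-(3,4-dimethoxyphenyl)-3-(dimethylamino)-1-[2-fluoro-4-(3-methylbut-2-en-1-yloxy)phenyl]prop-2-en-1-one F3. Heating F3 with K2CO3 in wet DMF (90 °C) should hydrolyse the enaminone slowly to the enolate of 7, at a temperature where SNAr closure is already fast. The sequence comes back to the route at target 8.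

Step 3. Conjugate addition of hydroperoxide to an enone deactivated by the electron-rich ring B may be slow, so that retro-aldol cleavage or attack of hydroperoxide at the activated C–F position takes over. The benzylic epoxide may also open under traces of acid during isolation. The fallback is a Darzens construction that forms the Cα–Cβ bond and the epoxide together and needs no peroxide; it sets out from ketone 3. LiN(SiMe3)2/Me3SiCl (THF, −78 °C) should give the silyl enol ether {1-[2-fluoro-4-(3-methylbut-2-en-1-yloxy)phenyl]ethenyl}oxy(trimethyl)silane F4. N-Chlorosuccinimide (THF, 0 °C) should convert it to the α-chloro ketone 2-chloro-1-[2-fluoro-4-(3-methylbut-2-en-1-yloxy)phenyl]ethan-1-one F5. Darzens condensation of F5 with veratraldehyde 4 (KOtBu, THF/tBuOH, 0 °C) should give the trans-epoxy ketone and so return to the route at 6, which would be carried into step 4 without chromatography.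

Step 2. Once the enone has formed, hydroxide or ethoxide may displace the ketone-activated fluoride, and the resulting 2'-oxygenated chalcone would divert towards a flavanone; the condensation may also stall. The fallback is a directed aldol addition with separate dehydration and no nucleophilic base; it sets out from ketone 3. LiN(iPr)2 (THF, −78 °C) followed by aldehyde 4 and a quench with aqueous NH4Cl should give the racemic β-hydroxy ketone 3-(3,4-dimethoxyphenyl)-1-[2-fluoro-4-(3-methylbut-2-en-1-yloxy)phenyl]-3-hydroxypropan-1-one F6. MsCl/Et3N (CH2Cl2, 0 °C to rt) should convert it to the mesylate 1-(3,4-dimethoxyphenyl)-3-[2-fluoro-4-(3-methylbut-2-en-1-yloxy)phenyl]-3-oxopropyl methanesulfonate F7, which should eliminate in the flask (E1cB) to the (E)-enone, returning to the route at chalcone 5.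

**Further compounds**
F1 | step 4 | 4-bromoveratrole (4-bromo-1,2-dimethoxybenzene) | COc1ccc(Br)cc1OC
F2 | step 4 | 2-(3,4-dimethoxyphenyl)-1-[2-fluoro-4-(3-methylbut-2-en-1-yloxy)phenyl]ethan-1-one | COc1ccc(CC(=O)c2ccc(OCC=C(C)C)cc2F)cc1OC
F3 | step 4 | (E)-2-(3,4-dimethoxyphenyl)-3-(dimethylamino)-1-[2-fluoro-4-(3-methylbut-2-en-1-yloxy)phenyl]prop-2-en-1-one | CN(C)/C=C(\c1ccc(OC)c(OC)c1)C(=O)c1ccc(OCC=C(C)C)cc1F
F4 | step 3 | {1-[2-fluoro-4-(3-methylbut-2-en-1-yloxy)phenyl]ethenyl}oxy(trimethyl)silane | C=C(O[Si](C)(C)C)c1ccc(OCC=C(C)C)cc1F
F5 | step 3 | 2-chloro-1-[2-fluoro-4-(3-methylbut-2-en-1-yloxy)phenyl]ethan-1-one | O=C(CCl)c1ccc(OCC=C(C)C)cc1F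
F6 | step 2 | racemic 3-(3,4-dimethoxyphenyl)-1-[2-fluoro-4-(3-methylbut-2-en-1-yloxy)phenyl]-3-hydroxypropan-1-one | COc1ccc(C(O)CC(=O)c2ccc(OCC=C(C)C)cc2F)cc1OC
F7 | step 2 | racemic 1-(3,4-dimethoxyphenyl)-3-[2-fluoro-4-(3-methylbut-2-en-1-yloxy)phenyl]-3-oxopropyl methanesulfonate | COc1ccc(C(OS(C)(=O)=O)CC(=O)c2ccc(OCC=C(C)C)cc2F)cc1OC
A1 | direct plan | 7-hydroxychroman-4-one | O=C1CCOc2cc(O)ccc12
A2 | direct plan | 4,7-bis(trimethylsilyloxy)-2H-chromene | C[Si](C)(C)OC1=CCOc2cc(O[Si](C)(C)C)ccc12
A3 | direct plan | veratrole (1,2-dimethoxybenzene) | COc1ccccc1OC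
A4 | direct plan | racemic 7-hydroxy-3-(3,4-dimethoxyphenyl)chroman-4-one | COc1ccc(cc1OC)C1COc2cc(O)ccc2C1=O
A5 | direct plan | 7-hydroxy-3-(3,4-dimethoxyphenyl)-4H-chromen-4-one | COc1ccc(cc1OC)-c1coc2cc(O)ccc2c1=O
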